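**Strategy.** The target is cut at its three ester C–O linkages into units A (dihydroxybutanoyl), B and D (hydroxybutanoyl) and C (resorcylate). Everything rests on unit C. Its carboxyl carbon sits on the benzene ring ortho to the CH2–CH(CH3)–O chain, and without it the ring has two equivalent C–H bonds (C2–H, C6–H), each beside an oxygen-bearing carbon. The free hydroxyl of (R)-1-[3,5-bis(benzyloxy)phenyl]propan-2-ol guides palladium to one of them. CO insertion then forms the aryl–C(=O) and acyl–O bonds and closes the six-membered isochroman-1-one ring in one operation. All-benzyl protection allows a single final hydrogenolysis.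

Key step: step 2

Configuration read from the target SMILES: unit A C3 (R), unit B C3 (R), unit C carbinol (R), unit D C3 (S).
Assumption: 1,3-bis(benzyloxy)-5-bromobenzene and tert-butyl (R)-3-hydroxybutanoate are taken as catalogue compounds.
Abbreviations: Bn = benzyl, TBS = tert-butyldimethylsilyl.

Step 1
Reactants: 1 1,3-bis(benzyloxy)-5-bromobenzene; 2 (R)-propylene oxide
Product: 4 (R)-1-[3,5-bis(benzyloxy)phenyl]propan-2-ol, via arylmagnesium bromide 3 (not isolated)
Conditions: Mg, THF, reflux; then CuI (10 mol %), 2, THF, −30 → 0 °C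
Reagents that add atoms: magnesium, [Mg] (stays only in 3)
Why: Copper-catalysed Grignard opening of a terminal epoxide is an SN2 attack at the unhindered CH2, so the C–O stereocentre bought with 2 passes unchanged into 4 as (R), and the phenol protection needed at the end is already in place.

Step 2
Reactants: 4 (R)-1-[3,5-bis(benzyloxy)phenyl]propan-2-ol
Product: 5 (R)-6,8-bis(benzyloxy)-3-methylisochroman-1-one
Conditions: CO (1 atm), Pd(OAc)2 (10 mol %), Boc-L-Leu-OH (20 mol %), AgOAc (3 equiv), Li2CO3 (1 equiv), CH2Cl2, sealed vessel, 100–110 °C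
Reagents that add atoms: carbon monoxide, [C-]#[O+]
Why: The alkoxide of 4 binds divalent palladium, and the Boc-leucinate ligand serves as internal base for concerted metalation–deprotonation of C2–H (or the equivalent C6–H), giving a six-membered oxapalladacycle. CO inserts into the aryl–palladium bond to give a seven-membered acylpalladium alkoxide, C–O reductive elimination from this chelate closes the six-membered lactone ring, and AgOAc returns zerovalent palladium to the divalent state. The closest known reaction type is the hydroxyl-directed, amino-acid-ligand-accelerated C–H carbonylation of 2-arylethanols to isochroman-1-ones, in which secondary carbinols are the demanding members of the scope. No stereocentre is formed, and the (R)-carbinol carbon only carries the directing oxygen, so it becomes C3 of 5 with its configuration kept. Site selectivity against C4–H between the two benzyloxy groups is secured by the tether, because only C2 and C6 can be reached through a six-membered palladacycle and these two are equivalent, so a single isomer should result. Chemoselectivity against β-hydride elimination of the palladium alkoxide to the ketone is helped by the electron-rich ring (the reacting carbon is ortho and para to oxygen) and by the ligand, both of which speed up C–H cleavage.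

Step 3
Reactants: 5 (R)-6,8-bis(benzyloxy)-3-methylisochroman-1-one
Product: 6 potassium 2,4-bis(benzyloxy)-6-[(R)-2-hydroxypropyl]benzoate
Conditions: KOH (1.2 equiv), EtOH–H2O, 80 °C; evaporate, dry by toluene azeotrope
Reagents that add atoms: potassium hydroxide, [K+].[OH-]
Why: Saponification opens the lactone at the acyl carbon without touching the carbinol centre or the benzyl ethers, and keeping the product as the dry potassium salt, never acidified, blocks re-closure of the ring.

Step 4
Reactants: 6 potassium 2,4-bis(benzyloxy)-6-[(R)-2-hydroxypropyl]benzoate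
Product: 8 2,4-bis(benzyloxy)-6-[(R)-2-(tert-butyldimethylsilyloxy)propyl]benzoic acid, via bis-silyl compound 7 (not isolated)
Conditions: TBSCl (3 equiv), imidazole (5 equiv), DMF, rt; then K2CO3, MeOH–THF–H2O, rt; aq KHSO4 to pH 4, 0 °C
Reagents that add atoms: TBSCl, CC(C)(C)[Si](C)(C)Cl
Why: Exhaustive silylation caps the hydroxyl before any free acid exists, and the far more labile silyl ester is then cleaved selectively at silicon by carbonate in aqueous methanol, so acidification can no longer lead back to the lactone.

Step 5
Reactants: 9 methyl (R)-3-hydroxybutanoate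
Product: 10 benzyl (R)-3-hydroxybutanoate
Conditions: BnOH (5 equiv), Ti(OiPr)4 (5 mol %), toluene, 110 °C, MeOH distilled off
Reagents that add atoms: benzyl alcohol, OCc1ccccc1
Why: Titanate-catalysed transesterification exchanges only the alkoxy partner of the ester, leaves the (R)-carbinol untouched and installs a carboxyl protection that falls in the final hydrogenolysis, which a methyl ester beside three other ester linkages could not do.

Step 6
Reactants: 8 2,4-bis(benzyloxy)-6-[(R)-2-(tert-butyldimethylsilyloxy)propyl]benzoic acid; 10 benzyl (R)-3-hydroxybutanoate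
Product: 11 (S)-4-(benzyloxy)-4-oxobutan-2-yl 2,4-bis(benzyloxy)-6-[(R)-2-(tert-butyldimethylsilyloxy)propyl]benzoate
Conditions: PPh3, DIAD, toluene, 0 °C → rt
Reagents that add atoms: none
Why: The Mitsunobu esterification activates the alcohol instead of the crowded 2,6-disubstituted acyl carbon, and SN2 displacement of the oxyphosphonium group by the carboxylate inverts the (R)-carbinol of 10 to the (S)-centre of unit D.

Step 7
Reactants: 11 (S)-4-(benzyloxy)-4-oxobutan-2-yl 2,4-bis(benzyloxy)-6-[(R)-2-(tert-butyldimethylsilyloxy)propyl]benzoate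
Product: 12 (S)-4-(benzyloxy)-4-oxobutan-2-yl 2,4-bis(benzyloxy)-6-[(R)-2-hydroxypropyl]benzoate
Conditions: HF·pyridine, THF, 0 °C → rt
Reagents that add atoms: none
Why: Fluoride-mediated desilylation in a mildly acidic, non-basic medium removes the secondary TBS ether without E1cB loss of the β-aroyloxy group and without alkoxide-driven lactonisation.

Step 8
Reactants: 13 (R)-benzyl glycidyl ether
Product: 14 (R)-1-(benzyloxy)pent-4-en-2-ol
Conditions: CH2=CHMgBr, CuI (10 mol %), THF, −40 → 0 °C
Reagents that add atoms: vinylmagnesium bromide, C=C[Mg]Br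
Why: Copper-catalysed Grignard opening of the epoxide at its terminal carbon (SN2) leaves the C–O stereocentre untouched, and since the CIP ranking O > CH2OBn > CH2 is unchanged the alcohol is (R), with the vinyl group serving as a masked carboxyl carbon.

Step 9
Reactants: 14 (R)-1-(benzyloxy)pent-4-en-2-ol
Product: 15 (R)-4,5-bis(benzyloxy)pent-1-ene
Conditions: NaH, BnBr, DMF, 0 °C → rt
Reagents that add atoms: benzyl bromide, BrCc1ccccc1
Why: Williamson etherification of a homoallylic alkoxide has no elimination or epimerisation pathway and is placed here, before any carbonyl group exists, so that strong base can be used safely.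

Step 10
Reactants: 15 (R)-4,5-bis(benzyloxy)pent-1-ene
Product: 17 (R)-3,4-bis(benzyloxy)butanoic acid, via aldehyde 16 (not isolated)
Conditions: O3, CH2Cl2, −78 °C; Me2S, → rt; concentrate; NaClO2, NaH2PO4, 2-methyl-2-butene, t-BuOH–H2O, rt
Reagents that add atoms: ozone, [O-][O+]=O; sodium chlorite, [Na+].[O-]Cl=O
Why: Ozonolysis cleaves the terminal alkene far faster than it attacks benzyl ethers, and the crude β-alkoxy aldehyde goes straight into a Pinnick oxidation, whose buffered medium avoids β-elimination and leaves C3 untouched.

Step 11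
Reactants: 17 (R)-3,4-bis(benzyloxy)butanoic acid; 18 tert-butyl (R)-3-hydroxybutanoate
Product: 19 tert-butyl (R)-3-{[(R)-3,4-bis(benzyloxy)butanoyl]oxy}butanoate
Conditions: DCC, DMAP (10 mol %), CH2Cl2, 0 °C → rt
Reagents that add atoms: none
Why: The Steglich esterification forms the bond at the acyl carbon of 17, so the (R)-carbinol of 18 is retained as the centre of unit B, and benzyloxide is too poor a leaving group for β-elimination from the activated acid.

Step 12
Reactants: 19 tert-butyl (R)-3-{[(R)-3,4-bis(benzyloxy)butanoyl]oxy}butanoate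
Product: 20 (R)-3-{[(R)-3,4-bis(benzyloxy)butanoyl]oxy}butanoic acid
Conditions: TFA–CH2Cl2 (1:4), 0 °C → rt
Reagents that add atoms: none
Why: Acidolysis of the tert-butyl ester by alkyl–oxygen cleavage through the tert-butyl cation frees the acid without base, so the β-acyloxy ester cannot eliminate, and the alkyl benzyl ethers are stable to these conditions.

Step 13
Reactants: 12 (S)-4-(benzyloxy)-4-oxobutan-2-yl 2,4-bis(benzyloxy)-6-[(R)-2-hydroxypropyl]benzoate; 20 (R)-3-{[(R)-3,4-bis(benzyloxy)butanoyl]oxy}butanoic acid
Product: 21 (S)-4-(benzyloxy)-4-oxobutan-2-yl 2,4-bis(benzyloxy)-6-[(R)-2-({(R)-3-[((R)-3,4-bis(benzyloxy)butanoyl)oxy]butanoyl}oxy)propyl]benzoate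
Conditions: DCC, DMAP (10 mol %), CH2Cl2, −10 °C → rt
Reagents that add atoms: none
Why: The Steglich esterification acylates the secondary hydroxyl of 12 with retention at its carbinol carbon, and low temperature with only catalytic DMAP keeps β-elimination of the acyl donor and back-lactonisation slow.

Step 14
Reactants: 21 penta-benzyl derivative of the target
Product: 22 target
Conditions: H2 (1 atm), Pd(OH)2/C, EtOAc–THF, rt
Reagents that add atoms: none
Why: Catalytic hydrogenolysis removes two aryl benzyl ethers, two alkyl benzyl ethers and the benzyl ester together under neutral conditions, so the γ-hydroxy ester of unit A is unveiled without acid or base that could trigger lactonisation, and no ester C–O bond is benzylic.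

Compound list
1 | 1,3-bis(benzyloxy)-5-bromobenzene | Brc1cc(OCc2ccccc2)cc(OCc2ccccc2)c1 | starting material
2 | (R)-propylene oxide | C[C@@H]1CO1 | starting material
3 | [3,5-bis(benzyloxy)phenyl]magnesium bromide | Br[Mg]c1cc(OCc2ccccc2)cc(OCc2ccccc2)c1 | intermediate
4 | (R)-1-[3,5-bis(benzyloxy)phenyl]propan-2-ol | C[C@@H](O)Cc1cc(OCc2ccccc2)cc(OCc2ccccc2)c1 | intermediate
5 | (R)-6,8-bis(benzyloxy)-3-methylisochroman-1-one | C[C@@H]1Cc2cc(OCc3ccccc3)cc(OCc3ccccc3)c2C(=O)O1 | intermediate
6 | potassium 2,4-bis(benzyloxy)-6-[(R)-2-hydroxypropyl]benzoate | C[C@@H](O)Cc1cc(OCc2ccccc2)cc(OCc2ccccc2)c1C(=O)[O-].[K+] | intermediate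
7 | tert-butyldimethylsilyl 2,4-bis(benzyloxy)-6-[(R)-2-(tert-butyldimethylsilyloxy)propyl]benzoate | C[C@@H](O[Si](C)(C)C(C)(C)C)Cc1cc(OCc2ccccc2)cc(OCc2ccccc2)c1C(=O)O[Si](C)(C)C(C)(C)C | intermediate
8 | 2,4-bis(benzyloxy)-6-[(R)-2-(tert-butyldimethylsilyloxy)propyl]benzoic acid | C[C@@H](O[Si](C)(C)C(C)(C)C)Cc1cc(OCc2ccccc2)cc(OCc2ccccc2)c1C(=O)O | intermediate
9 | methyl (R)-3-hydroxybutanoate | C[C@@H](O)CC(=O)OC | starting material
10 | benzyl (R)-3-hydroxybutanoate | C[C@@H](O)CC(=O)OCc1ccccc1 | intermediate
11 | (S)-4-(benzyloxy)-4-oxobutan-2-yl 2,4-bis(benzyloxy)-6-[(R)-2-(tert-butyldimethylsilyloxy)propyl]benzoate | C[C@@H](O[Si](C)(C)C(C)(C)C)Cc1cc(OCc2ccccc2)cc(OCc2ccccc2)c1C(=O)O[C@@H](C)CC(=O)OCc3ccccc3 | intermediate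
12 | (S)-4-(benzyloxy)-4-oxobutan-2-yl 2,4-bis(benzyloxy)-6-[(R)-2-hydroxypropyl]benzoate | C[C@@H](O)Cc1cc(OCc2ccccc2)cc(OCc2ccccc2)c1C(=O)O[C@@H](C)CC(=O)OCc3ccccc3 | intermediate
13 | (R)-benzyl glycidyl ether | C(OCc1ccccc1)[C@H]1CO1 | starting material
14 | (R)-1-(benzyloxy)pent-4-en-2-ol | C=CC[C@@H](O)COCc1ccccc1 | intermediate
15 | (R)-4,5-bis(benzyloxy)pent-1-ene | C=CC[C@@H](OCc1ccccc1)COCc1ccccc1 | intermediate
16 | (R)-3,4-bis(benzyloxy)butanal | O=CC[C@@H](OCc1ccccc1)COCc1ccccc1 | intermediate
17 | (R)-3,4-bis(benzyloxy)butanoic acid | OC(=O)C[C@@H](OCc1ccccc1)COCc1ccccc1 | intermediate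
18 | tert-butyl (R)-3-hydroxybutanoate | C[C@@H](O)CC(=O)OC(C)(C)C | starting material
19 | tert-butyl (R)-3-{[(R)-3,4-bis(benzyloxy)butanoyl]oxy}butanoate | C[C@H](CC(=O)OC(C)(C)C)OC(=O)C[C@@H](OCc1ccccc1)COCc1ccccc1 | intermediate
20 | (R)-3-{[(R)-3,4-bis(benzyloxy)butanoyl]oxy}butanoic acid | C[C@H](CC(=O)O)OC(=O)C[C@@H](OCc1ccccc1)COCc1ccccc1 | intermediate
21 | penta-benzyl derivative of the target | C[C@H](CC(=O)O[C@H](C)Cc1cc(OCc2ccccc2)cc(OCc3ccccc3)c1C(=O)O[C@@H](C)CC(=O)OCc4ccccc4)OC(=O)C[C@@H](OCc5ccccc5)COCc6ccccc6 | intermediate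
22 | target | C[C@H](CC(=O)O[C@H](C)Cc1cc(O)cc(O)c1C(=O)O[C@@H](C)CC(=O)O)OC(=O)C[C@@H](O)CO | target

Total steps: 14. Longest linear sequence: 8 steps (1, 2, 3, 4, 6, 7, 13, 14) from 1.

Steps most likely to fail

**Step 2.** Three processes may together stall the carbonylation:
- β-hydride elimination from the palladium alkoxide, which oxidises the directing carbinol;
- reduction of the catalyst by CO to inactive metal;
- slow C–H cleavage at a position crowded by the chain and a benzyloxy group.

The fallback sets out from 4 and makes the carbon–palladium bond by oxidative addition instead of C–H cleavage. Electrophilic iodination (NIS, MeCN, 0 °C) is expected at the ring carbon next to the chain. That carbon is para to one benzyloxy group, ortho to the other and less crowded than C4. The iodination should give (R)-1-[3,5-bis(benzyloxy)-2-iodophenyl]propan-2-ol F1. Carbonylative lactonisation of this halo alcohol under zerovalent palladium catalysis (PdCl2(PPh3)2, CO 1 atm, K2CO3, DMF, 80 °C) needs no oxidant, so the carbinol is safe. It comes back to the route at 5.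

**Step 6.** The β-hydroxy ester may dehydrate through E1cB-type collapse of its oxyphosphonium salt. Capture by the crowded carboxylate may also be slow, so the alcohol could be consumed without ester formation.

The fallback sets out from 8 and replaces alcohol activation with inversion by acyl activation with retention, so the opposite enantiomer of the alcohol is used. Under neutral conditions, 1-chloro-N,N,2-trimethylprop-1-en-1-amine (CH2Cl2, 0 °C) should convert 8 into 2,4-bis(benzyloxy)-6-[(R)-2-(tert-butyldimethylsilyloxy)propyl]benzoyl chloride F2. This is combined with benzyl (S)-3-hydroxybutanoate F3, made from commercial methyl (S)-3-hydroxybutanoate by the protocol of step 5, in pyridine–CH2Cl2 with catalytic DMAP. The (S)-centre is then bought rather than made, and the sequence comes back to the route at 11.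

**Step 13.** Base-induced β-elimination of the acyloxy group in the activated acyl donor would cut unit A off. Back-closure of the lactone under DMAP is a second danger. Both may compete with the slow acylation of a hindered secondary alcohol.

The fallback sets out from 12 and grows the chain one unit at a time, using acyl donors whose β-substituent is a poor leaving group. Compound 9 is silylated (TBSCl, imidazole, DMF) to methyl (R)-3-(tert-butyldimethylsilyloxy)butanoate F4. Saponification (LiOH, THF–H2O) then gives (R)-3-(tert-butyldimethylsilyloxy)butanoic acid F5. Steglich esterification of 12 with this acid should give the silyl-capped B–C–D triester F6, and HF·pyridine frees the B–C–D alcohol F7. A second Steglich esterification with acid 17 comes back to the route at 21.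

Further compounds
F1 | step 2 | (R)-1-[3,5-bis(benzyloxy)-2-iodophenyl]propan-2-ol | C[C@@H](O)Cc1cc(OCc2ccccc2)cc(OCc2ccccc2)c1I
F2 | step 6 | 2,4-bis(benzyloxy)-6-[(R)-2-(tert-butyldimethylsilyloxy)propyl]benzoyl chloride | C[C@@H](O[Si](C)(C)C(C)(C)C)Cc1cc(OCc2ccccc2)cc(OCc2ccccc2)c1C(=O)Cl
F3 | step 6 | benzyl (S)-3-hydroxybutanoate | C[C@H](O)CC(=O)OCc1ccccc1
F4 | step 13 | methyl (R)-3-(tert-butyldimethylsilyloxy)butanoate | C[C@@H](O[Si](C)(C)C(C)(C)C)CC(=O)OC
F5 | step 13 | (R)-3-(tert-butyldimethylsilyloxy)butanoic acid | C[C@@H](O[Si](C)(C)C(C)(C)C)CC(=O)O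
F6 | step 13 | silyl-capped B–C–D triester | C[C@@H](O[Si](C)(C)C(C)(C)C)CC(=O)O[C@H](C)Cc1cc(OCc2ccccc2)cc(OCc2ccccc2)c1C(=O)O[C@@H](C)CC(=O)OCc3ccccc3
F7 | step 13 | B–C–D alcohol | C[C@@H](O)CC(=O)O[C@H](C)Cc1cc(OCc2ccccc2)cc(OCc2ccccc2)c1C(=O)O[C@@H](C)CC(=O)OCc3ccccc3
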